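The numbers in the tables were computed on assumed constants, noise included.

We must choose between two flasks of one charge, south-east at 25 °C and south at 10 °C, for double product after 10 min.

| flask | substrate | partner | capture agent | temperature | remark | time |
|---|---|---|---|---|---|---|
| ash | 28 mM | 40 mM | 0.40 mM | 5 °C | run made earlier |  |
| larch | 44 mM | 40 mM | 0.40 mM | 18 °C | run made earlier |  |
| alder | 20 mM | 20 mM | 0.40 mM | 5 °C | run made earlier |  |
| south-east | 20 mM | 40.0 mM | 0.400 mM | 25 °C |  | 10 min |
| south | 20 mM | 40.0 mM | 0.400 mM | 10 °C |  | 10 min |

| run | time / min | double product / % |
|---|---|---|
| ash | 1.33 | 2.0 |
| ash | 4.00 | 4.8 |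
| ash | 8.00 | 14.7 |
| ash | 10.0 | 19.0 |
| ash | 15.0 | 26.3 |
| larch | 0.500 | 0.9 |
| larch | 0.833 | 2.6 |
| larch | 1.50 | 5.9 |
| larch | 3.00 | 10.2 |
| larch | 6.00 | 14.2 |
| alder | 1.33 | 1.9 |
| alder | 4.00 | 1.6 |
| alder | 8.00 | 5.8 |
| alder | 10.0 | 7.0 |
| alder | 15.0 | 10.3 |

(standard deviation of a reading: 1 percentage point)

1. the best flask by amount of double product, in percent of the substrate charged; "all alike" if 1.5 percentage points covers them all (south-east / south / all alike)
2. amount of double product at the end, in percent of the substrate charged, south-east
3. amount of double product at the end, in percent of the substrate charged, south

- what may be going on: mono adduct + capture agent -> trapped intermediate; partner -> decomposition product; partner + mono adduct -> double product; substrate + partner -> mono adduct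

The runs seem to speak against heat: larch at 18 °C stood at 14.2% after 6.00 min, lower than ash at 5 °C, with 26.3% after 15.0 min. But larch was charged partner equal to 90.9% of its substrate, and each substrate converted takes one partner, each double product a second. Suppose the whole larch charge of partner is consumed at that last reading. Then the substrate left is a = 23.3% and the mono adduct m = 62.5%, both of the substrate charged and both carrying the scatter of the reading.

Dividing the two rate laws removes partner and clock: m = (a^σ − a)/(1 − σ). The capture agent charged in south-east and south equals 2.00% of their substrate, and each capture agent takes one mono adduct; we leave this trapped intermediate out as an approximation, so we take the double product as what remains of the charge after a and m, which can overstate it by up to that share. Solving at larch's point, from a first estimate of 0.171, we read 0.226 for σ, the second addition's rate constant over the first's, the selectivity factor. Taking σ as equal at every temperature, heat only moves a flask along this curve. South-east and south have partner at 200% of their substrate. We judge that south reaches a near 10.0% and south-east near 1.00%, so our reckoning gives 26.1% for south and 54.7% for south-east.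

The forecast, against our ranking, names south, with 12% (8% to 17%) for south-east and 20% (15% to 25%) for south, on the ground that “Partner decomposition must be steep”.

The simulation gives 57.2% in south-east, higher than the 31.6% in south, so south-east is the better flask.

    mono adduct + capture agent → trapped intermediate (k = 0.923 /M/s, Ea = 53.0 kJ/mol)
    partner → decomposition product (k = 1.35 × 10⁻⁵ /s, Ea = 99.0 kJ/mol)
    partner + mono adduct → double product (k = 0.124 /M/s, Ea = 44.0 kJ/mol)
    substrate + partner → mono adduct (k = 0.470 /M/s, Ea = 51.0 kJ/mol)
    (constants at 25 °C)

South-east ended with 1.19% of its substrate left, and the curve with σ at 0.226 gives 52.9% there. It still held 39.6% as mono adduct, through the shrinking partner and the short time together: with partner held at its charge south-east gives 91.3%, and read at 100 min it gives 92.0%. The neighbour of south-east charged with 50 mM of substrate ended with partner at 0.0707% and substrate at 31.3%, where the curve gives 9.77% and that flask 11.1%.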